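## Retrosynthetic overview

1. The target is epicatechin-(4β→8)-epifisetinidol-(4β→8)-catechin. Units are tagged t for top, m for middle and b for bottom, each with benzo ring A, pyran ring C, catechol ring B and flavan numbering (for example C4-m, ring C-m).
2. Last skeletal event: ring C-m is closed at C4-m–C4a-m and, in the same operation, the C4-m–C8-b bond is made. C4-m is carried as a diethyl acetal, that is, as a geminal dication at the aldehyde oxidation level.
3. Enabling feature: C4-m is a methine between two oxygen-activated arene carbons. C4a-m is para to O7-m and ortho to O1-m, and its other ortho site C8-m is filled by unit t. C8-b lies between O7-b and O1-b, para to O5-b. C4-m also sits next to the axial O3-m of a 2,3-cis ring, which steers the second arylation to the 4β face.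
4. The open precursor comes from a top-unit phenol and a cis-aryl epoxide. The O1-m–C2-m bond forms by SN2 inversion, which fixes C2-m and C3-m. The phenol comes from the C4-t cation of 8-bromo-capped benzylated epicatechin and a 2,6-dioxygenated arylboronic acid, where ipso attack gives C4-t–C8-m.
5. Ring order: all rings of t and b are taken from natural (−)-epicatechin and (+)-catechin, and rings A-m and B-m are bought as arenes. Ring C-m is formed last, and one hydrogenolysis then removes thirteen benzyl groups and the bromine.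

Key step: step 16

Assumption: 2-iodoresorcinol, 4-bromo-1,2-bis(benzyloxy)benzene and 3,3-diethoxyprop-1-yne are taken as commercial. "4β" means trans to the 3-oxygen of a 2R,3R unit.

## Route

Step 1
Reactants: 1 (−)-epicatechin
Product: 2 5,7,3',4'-tetra-O-benzyl-(−)-epicatechin
Conditions: BnBr (4.4 equiv), K2CO3, DMF, 0 °C → rt, Ar
Reagents that add atoms: benzyl bromide BrCc1ccccc1
Why: Williamson etherification with a carbonate base alkylates only the four phenols, leaves the aliphatic 3-OH free and is mild enough not to epimerise C2.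

Step 2
Reactants: 2 5,7,3',4'-tetra-O-benzyl-(−)-epicatechin
Product: 3 8-bromo-5,7,3',4'-tetra-O-benzyl-(−)-epicatechin
Conditions: NBS (1.0 equiv), CH2Cl2, −78 → 0 °C
Reagents that add atoms: N-bromosuccinimide O=C1CCC(=O)N1Br
Why: Electrophilic aromatic bromination goes to C8, the most nucleophilic position of the phloroglucinol-type ring A, and installs a cap that later silences this ring as a nucleophile.

Step 3
Reactants: 3 8-bromo-5,7,3',4'-tetra-O-benzyl-(−)-epicatechin
Product: 4 8-bromo-5,7,3',4'-tetra-O-benzyl-4β-(2-ethoxyethoxy)epicatechin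
Conditions: DDQ (1.5 equiv), 2-ethoxyethanol (5 equiv), CH2Cl2, rt
Reagents that add atoms: 2-ethoxyethanol CCOCCO
Why: DDQ benzylic C–H oxidation (hydride abstraction at C4) gives a cation that the alcohol traps anti to the axial 3-OH, setting a 4β ether centre that is erased again in step 8.

Step 4
Reactants: 4 8-bromo-5,7,3',4'-tetra-O-benzyl-4β-(2-ethoxyethoxy)epicatechin
Product: 5 8-bromo-3,5,7,3',4'-penta-O-benzyl-4β-(2-ethoxyethoxy)epicatechin
Conditions: NaH, BnBr, n-Bu4NI (cat.), DMF, 0 °C → rt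
Reagents that add atoms: benzyl bromide BrCc1ccccc1
Why: Williamson etherification of the 3-OH is compatible with the base-stable 4-ether and prevents a boronate tether at O3 from delivering the aryl group to the wrong face in step 8.

Step 5
Reactants: 6 2-iodoresorcinol
Product: 7 3-(benzyloxy)-2-iodophenol
Conditions: BnBr (0.9 equiv), K2CO3, acetone, reflux; chromatography
Reagents that add atoms: benzyl bromide BrCc1ccccc1
Why: Statistical Williamson monoalkylation of a cheap symmetrical diol differentiates the two oxygens of ring A-m at the earliest point.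

Step 6
Reactants: 7 3-(benzyloxy)-2-iodophenol
Product: 8 1-(allyloxy)-3-(benzyloxy)-2-iodobenzene
Conditions: allyl bromide, K2CO3, DMF, rt
Reagents that add atoms: allyl bromide C=CCBr
Why: Williamson etherification masks the future O1-m as an allyl ether that tolerates organomagnesium reagents and Lewis acid and is removable beside benzyl ethers.

Step 7
Reactants: 8 1-(allyloxy)-3-(benzyloxy)-2-iodobenzene
Product: 11 [2-(allyloxy)-6-(benzyloxy)phenyl]boronic acid, via arylmagnesium chloride 9 (not isolated), via dimethyl boronate 10 (not isolated)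
Conditions: iPrMgCl·LiCl, THF, −20 °C; B(OMe)3, −20 °C → rt; aq NH4Cl
Reagents that add atoms: trimethyl borate COB(OC)OC; water O
Why: Iodine–magnesium exchange, accelerated by the two flanking alkoxy groups, followed by borylation and hydrolysis places boron exactly on the carbon between the two oxygens (future C8-m).

Step 8
Reactants: 5 8-bromo-3,5,7,3',4'-penta-O-benzyl-4β-(2-ethoxyethoxy)epicatechin; 11 [2-(allyloxy)-6-(benzyloxy)phenyl]boronic acid
Product: 13 4β-[2-(allyloxy)-6-(benzyloxy)phenyl]-8-bromo-3,5,7,3',4'-penta-O-benzylepicatechin, via flavan-4-t-yl cation 12 (not isolated)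
Conditions: 11 (1.5 equiv), TMSOTf (0.2 equiv), CH2Cl2, −78 → −20 °C
Reagents that add atoms: none
Why: In this Lewis-acid-promoted ipso-Friedel–Crafts coupling of a C4-activated flavan-3-ol ether with a 2,6-dioxygenated arylboronic acid, cation 12 is attacked at the boron-bearing carbon anti to the axial 3-benzyloxy group, which sets C4-t as 4β (3,4-trans), while the 8-bromine stops self-condensation.

Step 9
Reactants: 13 4β-[2-(allyloxy)-6-(benzyloxy)phenyl]-8-bromo-3,5,7,3',4'-penta-O-benzylepicatechin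
Product: 14 4β-[2-(benzyloxy)-6-hydroxyphenyl]-8-bromo-3,5,7,3',4'-penta-O-benzylepicatechin
Conditions: Pd(PPh3)4 (5 mol %), morpholine, THF, rt
Reagents that add atoms: none
Why: Tsuji–Trost-type deallylation with zerovalent palladium transfers the allyl group to morpholine at room temperature, where the hindered electron-rich aryl bromide and the benzyl ethers are inert.

Step 10
Reactants: 15 4-bromo-1,2-bis(benzyloxy)benzene; 16 3,3-diethoxyprop-1-yne
Product: 17 1,2-bis(benzyloxy)-4-(3,3-diethoxyprop-1-yn-1-yl)benzene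
Conditions: PdCl2(MeCN)2 (2 mol %), XPhos, Cs2CO3, MeCN, 80 °C
Reagents that add atoms: none
Why: Copper-free Sonogashira coupling with a bulky electron-rich phosphine handles the electron-rich aryl bromide and brings in C2-m, C3-m and C4-m with C4-m already at the acetal level.

Step 11
Reactants: 17 1,2-bis(benzyloxy)-4-(3,3-diethoxyprop-1-yn-1-yl)benzene
Product: 18 (Z)-1,2-bis(benzyloxy)-4-(3,3-diethoxyprop-1-en-1-yl)benzene
Conditions: H2 (1 atm), Pd/CaCO3 poisoned by Pb(OAc)2, quinoline, EtOAc, rt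
Reagents that add atoms: none
Why: Lindlar semihydrogenation adds hydrogen syn to the alkyne, gives the Z-alkene needed for a cis-epoxide and does not cleave benzyl ethers.

Step 12
Reactants: 18 (Z)-1,2-bis(benzyloxy)-4-(3,3-diethoxyprop-1-en-1-yl)benzene
Product: 19 (2S,3S)-2-[3,4-bis(benzyloxy)phenyl]-3-(diethoxymethyl)oxirane (cis)
Conditions: (S,S)-[N,N'-bis(3,5-di-tert-butylsalicylidene)cyclohexane-1,2-diaminato]MnCl (5 mol %), 4-phenylpyridine N-oxide, aq NaOCl (pH 11.3), CH2Cl2, 0 °C
Reagents that add atoms: sodium hypochlorite [Na+].[O-]Cl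
Why: Jacobsen–Katsuki epoxidation of a conjugated cis-alkene with the (S,S)-catalyst should deliver oxygen to the face that makes the benzylic carbon S (the sense seen with cis-β-methylstyrene and indene), setting both epoxide carbons, and the basic medium protects the acid-labile product.

Step 13
Reactants: 14 4β-[2-(benzyloxy)-6-hydroxyphenyl]-8-bromo-3,5,7,3',4'-penta-O-benzylepicatechin; 19 (2S,3S)-2-[3,4-bis(benzyloxy)phenyl]-3-(diethoxymethyl)oxirane
Product: 20 (1R,2S)-1-[3,4-bis(benzyloxy)phenyl]-3,3-diethoxy-1-(aryloxy)propan-2-ol in which the aryl group is ring A-m of 14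
Conditions: 19 (1.3 equiv), Cs2CO3 (0.3 equiv), DMF, 70 °C
Reagents that add atoms: none
Why: Base-mediated SN2 opening of the aryl epoxide by the phenoxide occurs at the benzylic carbon (the acetal-bearing carbon is inductively and sterically deactivated), inverts C2-m and retains C3-m, and so gives the syn aryloxy alcohol that maps onto a 2,3-cis ring.

Step 14
Reactants: 20 the hydroxy ether of step 13
Product: 21 (1R,2S)-2-O-benzyl ether of 20 (open precursor carrying the C4-m diethyl acetal)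
Conditions: NaH, BnBr, n-Bu4NI (cat.), DMF, 0 °C → rt
Reagents that add atoms: benzyl bromide BrCc1ccccc1
Why: Williamson etherification is safe here because the acetal leaves no acidic hydrogen next to C3-m, so neither epimerisation nor β-elimination of the aryloxide can occur.

Step 15
Reactants: 22 (+)-catechin
Product: 23 5,7,3',4'-tetra-O-benzyl-(+)-catechin
Conditions: BnBr (4.4 equiv), K2CO3, DMF, 0 °C → rt, Ar
Reagents that add atoms: benzyl bromide BrCc1ccccc1
Why: Williamson etherification of the four phenols gives the standard C8-nucleophilic catechin building block with both stereocentres untouched.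

Step 16
Reactants: 21 open acetal precursor; 23 5,7,3',4'-tetra-O-benzyl-(+)-catechin
Product: 27 protected trimer (thirteen benzyl ethers plus 8-t bromine; free 3-b hydroxyl), via oxocarbenium ion 24 (not isolated), via 4-m-ethoxyflavan 25 (not isolated), via flavan-4-m-yl cation 26 (not isolated)
Conditions: 23 (3 equiv), TMSOTf (0.3 equiv), 4 Å MS, CH2Cl2, −78 → −30 °C; Et3N quench
Reagents that add atoms: none
Why: Proposed new method: TMSOTf ionises the acetal of 21 to oxocarbenium ion 24, C4a-m attacks it (Friedel–Crafts, 6-exo-trig at the C=O+ bond) to close ring C-m as both C4-m epimers of 25, and a second ionisation merges them into the planar cation 26 (stabilised by O7-m para and O1-m ortho), which is captured by C8-b of 23. The closest known reaction types are the acid-induced cyclisation of aryloxyalkyl acetals onto their arene and the Lewis-acid coupling of 4-alkoxyflavan-3-ol ethers with tetra-O-benzylcatechin, and what is new is to run both at one geminally dielectrophilic carbon so that the pyran ring and the interflavan bond arise together. C4-m is the only new stereocentre and is controlled by the 2,3-cis half-chair of 26, in which the aryl group at C2-m is equatorial and the 3-m benzyloxy group axial, so that 23 adds anti to that group and gives the 3,4-trans (4β) bond. The step is stereoconvergent, because either epimer of 25, and also the alternative order (23 first, ring closure second, through the cation stabilised by ring A-b), leads to the same 3,4-trans product. Chemoselectivity needs ring closure to outrun a second intermolecular arylation, which the six-membered transition state and unit t at C8-m secure, since unit t blocks the other ortho site and turns the O1-m–C2-m bond towards C4a-m. It also needs 26 to be taken by 23 and not by ring A-t, which the 8-t bromine and the excess of 23 secure, and the acetal to ionise before the O1-m–C2-m ether and the C4-t–C8-m bond, which the more basic acetal oxygens and the low temperature secure.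

Step 17
Reactants: 27 protected trimer
Product: 28 epicatechin-(4β→8)-epifisetinidol-(4β→8)-catechin (target)
Conditions: H2 (1 atm), Pd(OH)2/C, THF–MeOH–H2O, rt
Reagents that add atoms: none
Why: Catalytic hydrogenolysis removes all thirteen benzyl ethers and the aryl bromine in one operation under neutral conditions that touch no stereocentre, pyran ring or interflavan bond.

## Compound list

1 | (−)-epicatechin, (2R,3R) | Oc1cc(O)c2c(c1)O[C@H](c1ccc(O)c(O)c1)[C@H](O)C2 | starting material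
2 | 5,7,3',4'-tetra-O-benzyl-(−)-epicatechin | C(c9ccccc9)Oc1cc(OCc9ccccc9)c2c(c1)O[C@H](c1ccc(OCc9ccccc9)c(OCc9ccccc9)c1)[C@H](O)C2 | intermediate
3 | 8-bromo-5,7,3',4'-tetra-O-benzyl-(−)-epicatechin | C(c9ccccc9)Oc1cc(OCc9ccccc9)c2c(c1Br)O[C@H](c1ccc(OCc9ccccc9)c(OCc9ccccc9)c1)[C@H](O)C2 | intermediate
4 | 8-bromo-5,7,3',4'-tetra-O-benzyl-4β-(2-ethoxyethoxy)epicatechin (2,3-cis-3,4-trans) | C(c9ccccc9)Oc1cc(OCc9ccccc9)c2c(c1Br)O[C@H](c1ccc(OCc9ccccc9)c(OCc9ccccc9)c1)[C@H](O)[C@H]2OCCOCC | intermediate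
5 | 8-bromo-3,5,7,3',4'-penta-O-benzyl-4β-(2-ethoxyethoxy)epicatechin | C(c9ccccc9)Oc1cc(OCc9ccccc9)c2c(c1Br)O[C@H](c1ccc(OCc9ccccc9)c(OCc9ccccc9)c1)[C@H](OCc9ccccc9)[C@H]2OCCOCC | intermediate
6 | 2-iodoresorcinol | Oc1cccc(O)c1I | starting material
7 | 3-(benzyloxy)-2-iodophenol | Oc1cccc(OCc2ccccc2)c1I | intermediate
8 | 1-(allyloxy)-3-(benzyloxy)-2-iodobenzene | C=CCOc1cccc(OCc2ccccc2)c1I | intermediate
9 | [2-(allyloxy)-6-(benzyloxy)phenyl]magnesium chloride (not isolated) | C=CCOc1cccc(OCc2ccccc2)c1[Mg]Cl | intermediate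
10 | dimethyl [2-(allyloxy)-6-(benzyloxy)phenyl]boronate (not isolated) | C=CCOc1cccc(OCc2ccccc2)c1B(OC)OC | intermediate
11 | [2-(allyloxy)-6-(benzyloxy)phenyl]boronic acid | C=CCOc1cccc(OCc2ccccc2)c1B(O)O | intermediate
12 | 8-bromo-penta-O-benzylepicatechin-4-yl cation (not isolated) | C(c9ccccc9)Oc1cc(OCc9ccccc9)c2c(c1Br)O[C@H](c1ccc(OCc9ccccc9)c(OCc9ccccc9)c1)[C@H](OCc9ccccc9)[CH+]2 | intermediate
13 | 4β-[2-(allyloxy)-6-(benzyloxy)phenyl]-8-bromo-3,5,7,3',4'-penta-O-benzylepicatechin | C(c9ccccc9)Oc1cc(OCc9ccccc9)c2c(c1Br)O[C@H](c1ccc(OCc9ccccc9)c(OCc9ccccc9)c1)[C@H](OCc9ccccc9)[C@H]2c1c(OCc9ccccc9)cccc1OCC=C | intermediate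
14 | 4β-[2-(benzyloxy)-6-hydroxyphenyl]-8-bromo-3,5,7,3',4'-penta-O-benzylepicatechin | C(c9ccccc9)Oc1cc(OCc9ccccc9)c2c(c1Br)O[C@H](c1ccc(OCc9ccccc9)c(OCc9ccccc9)c1)[C@H](OCc9ccccc9)[C@H]2c1c(OCc9ccccc9)cccc1O | intermediate
15 | 4-bromo-1,2-bis(benzyloxy)benzene | Brc1ccc(OCc2ccccc2)c(OCc2ccccc2)c1 | starting material
16 | 3,3-diethoxyprop-1-yne | C#CC(OCC)OCC | starting material
17 | 1,2-bis(benzyloxy)-4-(3,3-diethoxyprop-1-yn-1-yl)benzene | CCOC(OCC)C#Cc1ccc(OCc2ccccc2)c(OCc2ccccc2)c1 | intermediate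
18 | (Z)-1,2-bis(benzyloxy)-4-(3,3-diethoxyprop-1-en-1-yl)benzene | CCOC(OCC)/C=C\c1ccc(OCc2ccccc2)c(OCc2ccccc2)c1 | intermediate
19 | (2S,3S)-2-[3,4-bis(benzyloxy)phenyl]-3-(diethoxymethyl)oxirane (cis) | C(c9ccccc9)Oc1ccc(cc1OCc9ccccc9)[C@@H]1O[C@@H]1C(OCC)OCC | intermediate
20 | syn hydroxy ether: O1-m of 14 bonded to C2-m; (1R,2S)-1-aryl-1-aryloxy-3,3-diethoxypropan-2-ol | C(c9ccccc9)Oc1cc(OCc9ccccc9)c2c(c1Br)O[C@H](c1ccc(OCc9ccccc9)c(OCc9ccccc9)c1)[C@H](OCc9ccccc9)[C@H]2c1c(OCc9ccccc9)cccc1O[C@H](c1ccc(OCc9ccccc9)c(OCc9ccccc9)c1)[C@H](O)C(OCC)OCC | intermediate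
21 | open acetal precursor: 3-m O-benzyl ether of 20 | C(c9ccccc9)Oc1cc(OCc9ccccc9)c2c(c1Br)O[C@H](c1ccc(OCc9ccccc9)c(OCc9ccccc9)c1)[C@H](OCc9ccccc9)[C@H]2c1c(OCc9ccccc9)cccc1O[C@H](c1ccc(OCc9ccccc9)c(OCc9ccccc9)c1)[C@H](OCc9ccccc9)C(OCC)OCC | intermediate
22 | (+)-catechin, (2R,3S) | Oc1cc(O)c2c(c1)O[C@H](c1ccc(O)c(O)c1)[C@@H](O)C2 | starting material
23 | 5,7,3',4'-tetra-O-benzyl-(+)-catechin | C(c9ccccc9)Oc1cc(OCc9ccccc9)c2c(c1)O[C@H](c1ccc(OCc9ccccc9)c(OCc9ccccc9)c1)[C@@H](O)C2 | intermediate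
24 | O-ethyl oxocarbenium ion at C4-m (not isolated) | C(c9ccccc9)Oc1cc(OCc9ccccc9)c2c(c1Br)O[C@H](c1ccc(OCc9ccccc9)c(OCc9ccccc9)c1)[C@H](OCc9ccccc9)[C@H]2c1c(OCc9ccccc9)cccc1O[C@H](c1ccc(OCc9ccccc9)c(OCc9ccccc9)c1)[C@H](OCc9ccccc9)C=[O+]CC | intermediate
25 | ring-closed 4-m-ethoxyflavan, both C4-m epimers (not isolated) | C(c9ccccc9)Oc1cc(OCc9ccccc9)c2c(c1Br)O[C@H](c1ccc(OCc9ccccc9)c(OCc9ccccc9)c1)[C@H](OCc9ccccc9)[C@H]2c1c(OCc9ccccc9)ccc2c1O[C@H](c1ccc(OCc9ccccc9)c(OCc9ccccc9)c1)[C@H](OCc9ccccc9)C2OCC | intermediate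
26 | flavan-4-m-yl cation (not isolated) | C(c9ccccc9)Oc1cc(OCc9ccccc9)c2c(c1Br)O[C@H](c1ccc(OCc9ccccc9)c(OCc9ccccc9)c1)[C@H](OCc9ccccc9)[C@H]2c1c(OCc9ccccc9)ccc2c1O[C@H](c1ccc(OCc9ccccc9)c(OCc9ccccc9)c1)[C@H](OCc9ccccc9)[CH+]2 | intermediate
27 | protected trimer: 8-t-bromo, thirteen O-benzyl groups, free 3-b OH; both flavan-4-yl units 2,3-cis-3,4-trans | C(c9ccccc9)Oc1cc(OCc9ccccc9)c2c(c1Br)O[C@H](c1ccc(OCc9ccccc9)c(OCc9ccccc9)c1)[C@H](OCc9ccccc9)[C@H]2c1c(OCc9ccccc9)ccc2c1O[C@H](c1ccc(OCc9ccccc9)c(OCc9ccccc9)c1)[C@H](OCc9ccccc9)[C@H]2c1c(OCc9ccccc9)cc(OCc9ccccc9)c2c1O[C@H](c1ccc(OCc9ccccc9)c(OCc9ccccc9)c1)[C@@H](O)C2 | intermediate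
28 | epicatechin-(4β→8)-epifisetinidol-(4β→8)-catechin | Oc1cc(O)c2c(c1)O[C@H](c1ccc(O)c(O)c1)[C@H](O)[C@H]2c1c(O)ccc2c1O[C@H](c1ccc(O)c(O)c1)[C@H](O)[C@H]2c1c(O)cc(O)c2c1O[C@H](c1ccc(O)c(O)c1)[C@@H](O)C2 | target

## Step count and risks

Total step count: 17. Longest linear sequence: 10 steps (1, 2, 3, 4, 8, 9, 13, 14, 16, 17).

**Step 16 (labelled step).**
- What may go wrong: the acyclic O1-m–C2-m benzylic aryl ether may ionise before or along with the α-benzyloxy acetal, which fragments the precursor. Alternatively, C4-m may be arylated twice by the external nucleophile before the ring closes.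
- Fallback (known reactions only), from 21 and 23 back to 27:
  - The acetal of 21 is unmasked without Brønsted acid (TESOTf, 2,6-lutidine, CH2Cl2, then water) to the α-benzyloxy aldehyde F1.
  - 23 is brominated at C8 (NBS, CH2Cl2, −78 °C) to 8-bromo-tetra-O-benzylcatechin F2. After deprotonation and bromine–lithium exchange (n-BuLi, 2.1 equiv, THF, −78 °C), F2 adds to F1 to give the epimeric diaryl-type carbinols F3.
  - This 2,4,6-trioxygenated benzylic alcohol should ionise with a trace of weak acid (pyridinium p-toluenesulfonate, CH2Cl2, 0 °C). Under these conditions the benzylic aryl ether and the upper interflavan bond are inert.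
  - C4a-m closes ring C-m by intramolecular Friedel–Crafts alkylation to 27, and both carbinol epimers converge through one cation.

**Step 8.**
- What may go wrong: the cation may attack the less hindered position para to an alkoxy group instead of the boron-bearing carbon, or protodeboronation may precede coupling. Both processes erode the regiocontrol.
- Fallback, from 5 back to 14:
  - Ring A-m is introduced at the dihydro level, where the carbon between the two oxygens is the only nucleophilic one.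
  - Cyclohexane-1,3-dione is C-alkylated by 5 (Sc(OTf)3 cat., CH2Cl2, 0 °C, attack anti to the 3-benzyloxy group) to the 2-(flavan-4β-yl)cyclohexane-1,3-dione F4.
  - TBSOTf/Et3N gives the bis(silyloxy)cyclohexadiene F5. DDQ (1 equiv, 0 °C) dehydrogenates it to the bis-TBS resorcinol F6, and TBAF gives the 2-(flavan-4β-yl)resorcinol F7.
  - Monobenzylation (BnBr, 1 equiv, K2CO3) gives 14. The two hydroxyls are equivalent by rotation about C4-t–C8-m.

**Step 13.**
- What may go wrong: the SN2 opening may be sluggish because the phenoxide is flanked by unit t. Forcing conditions could then bring in SN1-type opening and loss of the inversion.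
- Fallback, from 7 and 19 back to 27 (the order of union is changed so that the ether is made on the small phenol):
  - 7 opens 19 under the same base catalysis to the iodoaryl hydroxy ether F8, and benzylation gives the iodoaryl acetal F9.
  - The cascade of step 16 with 23 gives the 8-m-iodo epifisetinidol-(4β→8)-catechin dimer F10.
  - Iodine–magnesium exchange with an extra equivalent of iPrMgCl·LiCl for the free hydroxyl, then borylation as in step 7, gives the C8-m boronic acid F11. Coupling F11 with 5 under the conditions of step 8 gives 27.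

## Further compounds

F1 | step 16 | α-benzyloxy aldehyde from 21 (C4-m as CHO) | C(c9ccccc9)Oc1cc(OCc9ccccc9)c2c(c1Br)O[C@H](c1ccc(OCc9ccccc9)c(OCc9ccccc9)c1)[C@H](OCc9ccccc9)[C@H]2c1c(OCc9ccccc9)cccc1O[C@H](c1ccc(OCc9ccccc9)c(OCc9ccccc9)c1)[C@H](OCc9ccccc9)C=O
F2 | step 16 | 8-bromo-5,7,3',4'-tetra-O-benzyl-(+)-catechin | C(c9ccccc9)Oc1cc(OCc9ccccc9)c2c(c1Br)O[C@H](c1ccc(OCc9ccccc9)c(OCc9ccccc9)c1)[C@@H](O)C2
F3 | step 16 | C4-m carbinol bearing the catechin-8-yl group, both epimers | C(c9ccccc9)Oc1cc(OCc9ccccc9)c2c(c1Br)O[C@H](c1ccc(OCc9ccccc9)c(OCc9ccccc9)c1)[C@H](OCc9ccccc9)[C@H]2c1c(OCc9ccccc9)cccc1O[C@H](c1ccc(OCc9ccccc9)c(OCc9ccccc9)c1)[C@H](OCc9ccccc9)C(O)c1c(OCc9ccccc9)cc(OCc9ccccc9)c2c1O[C@H](c1ccc(OCc9ccccc9)c(OCc9ccccc9)c1)[C@@H](O)C2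
F4 | step 8 | 2-(8-bromo-penta-O-benzylepicatechin-4β-yl)cyclohexane-1,3-dione | C(c9ccccc9)Oc1cc(OCc9ccccc9)c2c(c1Br)O[C@H](c1ccc(OCc9ccccc9)c(OCc9ccccc9)c1)[C@H](OCc9ccccc9)[C@H]2C1C(=O)CCCC1=O
F5 | step 8 | 1,3-bis(tert-butyldimethylsilyloxy)cyclohexa-1,3-diene carrying the flavan-4β-yl group at C2 | C(c9ccccc9)Oc1cc(OCc9ccccc9)c2c(c1Br)O[C@H](c1ccc(OCc9ccccc9)c(OCc9ccccc9)c1)[C@H](OCc9ccccc9)[C@H]2C1=C(O[Si](C)(C)C(C)(C)C)CCC=C1O[Si](C)(C)C(C)(C)C
F6 | step 8 | bis-TBS ether of the 2-(flavan-4β-yl)resorcinol | C(c9ccccc9)Oc1cc(OCc9ccccc9)c2c(c1Br)O[C@H](c1ccc(OCc9ccccc9)c(OCc9ccccc9)c1)[C@H](OCc9ccccc9)[C@H]2c1c(O[Si](C)(C)C(C)(C)C)cccc1O[Si](C)(C)C(C)(C)C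
F7 | step 8 | 2-(8-bromo-penta-O-benzylepicatechin-4β-yl)resorcinol | C(c9ccccc9)Oc1cc(OCc9ccccc9)c2c(c1Br)O[C@H](c1ccc(OCc9ccccc9)c(OCc9ccccc9)c1)[C@H](OCc9ccccc9)[C@H]2c1c(O)cccc1O
F8 | step 13 | (1R,2S)-1-[3-(benzyloxy)-2-iodophenoxy]-1-[3,4-bis(benzyloxy)phenyl]-3,3-diethoxypropan-2-ol | Ic1c(OCc9ccccc9)cccc1O[C@H](c1ccc(OCc9ccccc9)c(OCc9ccccc9)c1)[C@H](O)C(OCC)OCC
F9 | step 13 | 2-O-benzyl ether of F8 | Ic1c(OCc9ccccc9)cccc1O[C@H](c1ccc(OCc9ccccc9)c(OCc9ccccc9)c1)[C@H](OCc9ccccc9)C(OCC)OCC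
F10 | step 13 | 8-m-iodo benzylated epifisetinidol-(4β→8)-catechin dimer | Ic1c(OCc9ccccc9)ccc2c1O[C@H](c1ccc(OCc9ccccc9)c(OCc9ccccc9)c1)[C@H](OCc9ccccc9)[C@H]2c1c(OCc9ccccc9)cc(OCc9ccccc9)c2c1O[C@H](c1ccc(OCc9ccccc9)c(OCc9ccccc9)c1)[C@@H](O)C2
F11 | step 13 | C8-m boronic acid of the benzylated dimer | OB(O)c1c(OCc9ccccc9)ccc2c1O[C@H](c1ccc(OCc9ccccc9)c(OCc9ccccc9)c1)[C@H](OCc9ccccc9)[C@H]2c1c(OCc9ccccc9)cc(OCc9ccccc9)c2c1O[C@H](c1ccc(OCc9ccccc9)c(OCc9ccccc9)c1)[C@@H](O)C2
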